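# Proposed total synthesis of (3R,3'R,6'R)-lutein 3-O-myristate 3'-O-palmitate (CNP0230054.1)

Locants follow carotenoid numbering (ring C1–C6, chain C7–C15; primed numbers for the ε-half).

## The problem

The target is all-E (3R,3'R,6'R)-lutein with a tetradecanoate on O3 of the β-ring and a hexadecanoate on O3' of the ε-ring. Its spine is an unsymmetrical polyene with nine E chain double bonds between two different rings, so the chain must be joined in a fixed order, without alkoxide, acid, light or oxidants that scramble it. C3 on the β-ring is an isolated stereocenter and must be set on its own. C3' and C6' on the ε-ring are 1,4-related across C4'=C5', with O3' and the C7' chain trans (so O3' and H6' cis), and C3' is the only practical source of control for C6'. The ε-ring is the unconjugated, less stable double-bond isomer of the β-ring: H6' is doubly allylic and moves into conjugation with base, and the 3'-ester is allylic and ionizes with acid or Pd(0). The two secondary hydroxyls have nearly equal reactivity, so two different acyl groups cannot be placed selectively at the end.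

The feature that makes the key step possible lies in ring C1'–C6'. The array O3'–C3'–C4'=C5'–C6'–H6' has O and H on the same face. This is exactly what remains when an allylic diazene nitrogen at C4', cis to O3', hands its hydrogen suprafacially to C6' while the double bond moves from C5'=C6' to C4'=C5'. The ε-ring can therefore be made from a flat, conjugated β-type ring carrying a cis-3,4-epoxide next to C5=C6, which palladium opens with overall retention at C4.

## Retrosynthesis

**23 to 21 + 18 (cut C11=C12).** A Wittig reaction here joins a C25 aldehyde 21 to the β-C15 phosphonium salt 18 and leaves every methyl-bearing double bond preformed. A cut at C7=C8 would need olefination of a neopentyl, enolizable ring aldehyde. A cut at C15=C15' would need two C20 halves and longer linear sequences. The ester bonds are not cut: each half brings its own acyl group, so the diester problem is solved by convergence. The forward reaction must run without alkoxide base, which is why an epoxide is used as HBr acceptor.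

**21 to 11 + 19 (cut C11'=C12').** The same Wittig logic joins the ε-C15 salt 11 to the symmetrical C10 dialdehyde 19. The precursor is a commercial dialdehyde; the forward reaction must stop at mono-olefination, secured by an excess of 19.

**11 to 10 to 9 to 8 (C11'–P, O3'–acyl, C9'–C10').** The phosphonium salt comes from the tertiary vinyl carbinol 10 by ionization and capture at C11'. Compound 10 comes from diol 9 by acylation of the secondary hydroxyl, and 9 from (3R,6R)-3-hydroxy-α-ionone 8 by vinyl addition. Placing the acylation between Grignard addition and salt formation means the ester never meets an organometallic reagent. The alternative (ester reduction level at C11') would need hydride steps.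

**8 to 4 (key: C6'–H, C4'=C5' from C4–O, C5=C6).** The deconjugated ring and the C3'/C6' relationship of 8 are traced to vinyl epoxide 4, a flat dienone whose only stereo-elements are the two epoxide carbons. The neighbouring cuts (C6'–C7' bond formation on a preformed ring, or reduction of a 3'-ketone under remote control) either attack a neopentyl carbon or rely on weak 1,4-induction. The forward reaction must open C4–O with retention by nitrogen, then deliver hydrogen to C6 only. Compound 4 comes from achiral trienone 3 by one catalytic epoxidation of C3=C4.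

**18 to 17 to 16 to 15, and 15 to 12 to 3.** The β-half uses the same three operations (vinyl addition, acylation, salt formation) from (R)-3-hydroxy-β-ionone 15. C3–O of 15 is cut back to the same C3=C4 double bond of 3, as its ketal 12, by asymmetric hydroboration. Both rings thus diverge from one achiral compound: boron at C3 for the β-ring, oxygen across C3/C4 for the ε-ring.

**3 to 1.** The C3=C4 double bond comes from β-ionone 1 by allylic bromination at C4 and dehydrobromination.

## Roads not taken

**Alternative 1:** The obvious plan cuts the two ester C–O bonds last and makes free lutein A3 by the C15 + C10 + C15 double Wittig sequence. The ε-end would come from resolved (R)-α-ionone A1 through allylic oxidation to (6R)-3-oxo-α-ionone A2 and hydride reduction. The forward key step is the stepwise Wittig assembly of A3 followed by acylation. The chosen plan is better for three reasons. Reduction of A2 sets C3' under weak 1,4-control from C6' and gives cis/trans mixtures that must be separated. A1 itself needs a resolution. A3 has two secondary hydroxyls of nearly equal reactivity, so two different acyl groups would give statistical mixtures of mono- and diesters on the most sensitive compound of the route.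

**Alternative 2:** Cut C6'–C7' and form it by anti-SN2' addition of an alkenylcopper reagent to the vinyl epoxide A4 (3,4-epoxide of 2,6,6-trimethylcyclohexa-1,3-diene). This would set C6' and the ring–chain bond in one step. It was rejected because the nucleophile must attack a neopentyl diene terminus next to C1'Me2, where direct SN2 opening at C4' competes. In addition, A4 requires epoxidation of the disubstituted double bond of a volatile diene in the presence of its more nucleophilic trisubstituted one. The chosen plan delivers only hydrogen to the hindered carbon and epoxidizes a diene whose other double bonds are deactivated or shielded.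

**Alternative 3:** Cut the central C15=C15' bond and join two C20 aldehydes, (3R)-3-myristoyloxyretinal A5 and (3R,6R)-3-palmitoyloxy-α-retinal A6, by reductive carbonyl coupling (McMurry). This is a union of two carbons of like polarity. It was rejected because cross-coupling of two near-identical aldehydes is statistical, low-valent titanium cleaves allylic esters, and the central double bond is formed without geometric control. The stepwise Wittig assembly is unsymmetrical by construction and leaves the esters untouched.

Key step: step 3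

**Assumptions.**
- 3,4-Didehydro-β-ionone 3 is treated as not stocked and is made from β-ionone; where it can be bought, step 1 is dropped.
- The (S,S) hand of the Mn(salen) catalyst (step 2) and the (+) hand of Ipc2BH (step 8) are assigned from the accepted approach models for cis-disubstituted alkenes. The antipodal reagent is to be used if either sense proves to be the reverse.
- The carbinol center C9 formed in steps 4 and 9 is a mixture of epimers that is destroyed in steps 6 and 11; it is left undefined in the SMILES.
- Compound 2 is racemic.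

## Route

Step 1
Reactants: 1 β-ionone
Product: 3 3,4-didehydro-β-ionone, via 4-bromo-β-ionone 2 (not isolated)
Conditions: NBS, PhCF3, 80 °C; filter; then N,N-diethylaniline, pyridine, 90 °C
Reagents that add atoms: none
Why: Wohl–Ziegler bromination takes the ring allylic CH2 (C4), and E2 loss of HBr toward C3 gives the cross-ring diene; this is the classical entry to the 3,4-didehydro end group.

Step 2
Reactants: 3 3,4-didehydro-β-ionone
Product: 4 (3R,4S)-3,4-epoxy-β-ionone (cis-epoxide, oxygen on the face of the future O3')
Conditions: (S,S)-Mn(salen)Cl [N,N'-bis(3,5-di-tert-butylsalicylidene)-1,2-cyclohexanediamine complex] (5 mol%), m-CPBA, NMO, CH2Cl2, −78 °C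
Reagents that add atoms: m-chloroperbenzoic acid, OOC(=O)c1cccc(Cl)c1
Why: Jacobsen–Katsuki epoxidation; the oxo-manganese species should take the only cis-disubstituted double bond, which is also the one most remote from the carbonyl, while C5=C6 is tetrasubstituted and shielded by C1Me2 and C7=C8 is trans and enone-deactivated. Both epoxide centers are set by the catalyst through side-on approach of the conjugated cis-alkene.

Step 3
Reactants: 4 (3R,4S)-3,4-epoxy-β-ionone
Product: 8 (3R,6R)-3-hydroxy-α-ionone, via hydrazone adduct 5 (not isolated), via N-sulfonylhydrazine 6 (not isolated), via allylic diazene 7 (not isolated)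
Conditions: IPNBSH [N-isopropylidene-N'-(2-nitrobenzenesulfonyl)hydrazine] (1.2 equiv), Pd2(dba)3·CHCl3 (2.5 mol%), PPh3 (10 mol%), THF, 23 °C; then CF3CH2OH–H2O (1:1), 23 °C
Reagents that add atoms: none
Why: Proposed new method: Pd(0) adds to C5=C6 anti to the epoxide oxygen and ionizes C4–O to a zwitterionic C4–C6 π-allyl palladium alkoxide; the alkoxide deprotonates IPNBSH and the sulfonyl hydrazone nitrogen attacks C4 anti to palladium, so with overall retention and cis to O3, to give 5. Hydrolysis of the acetone hydrazone frees N-sulfonylhydrazine 6, which loses 2-nitrobenzenesulfinic acid to give diazene 7; 7 expels N2 in a concerted six-membered retro-ene shift that places its hydrogen on C6 on the face of the C4–N bond and moves the double bond to C4=C5. The closest known reaction types are the Pd-catalysed substitution of allylic carbonates by IPNBSH followed by sigmatropic loss of N2 from the monoalkyl diazene (stereospecific reductive allylic transposition) and the Pd-catalysed 1,2-opening of vinyl epoxides by acidic N–H nucleophiles with retention; new is their union on a vinyl epoxide whose allyl unit is conjugated to an enone and ends in a fully substituted carbon. No ring is closed. C3 keeps the configuration set in step 2, and the new stereocenter C6 is controlled by it through two stereospecific events (double inversion at C4, then suprafacial hydrogen transfer), so H6 should come out cis to O3 and the side chain trans, which is (3R,6R). The step needs N-attack at C4, secured by the blocked C6 terminus (fully substituted, next to C1Me2) and by hydrogen bonding of the pronucleophile to the C3 alkoxide; attack at the other open terminus C8 would give a diazene that is also 1,3-related to C6 and should deliver hydrogen to the same carbon and, through its E-forming transition state, to the same face. It also needs hydrogen delivery to C6 rather than a longer shift, secured by the six-membered transition state and by the pseudo-axial C4–N bond that A(1,2) strain with the C5 methyl enforces. The loss of conjugation is paid for by the loss of N2.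

Step 4
Reactants: 8 (3R,6R)-3-hydroxy-α-ionone
Product: 9 (3R,6R)-3-hydroxy-9-vinyl-α-ionol [(E)-5-[(1R,4R)-4-hydroxy-2,6,6-trimethylcyclohex-2-en-1-yl]-3-methylpenta-1,4-dien-3-ol, C9 epimers]
Conditions: CH2=CHMgBr (3 equiv), THF, −20 to 0 °C; then H2O/aq. NH4Cl
Reagents that add atoms: vinylmagnesium bromide, C=C[Mg]Br
Why: 1,2-addition of a vinyl Grignard reagent to the methyl enone after deprotonation of the 3-hydroxyl; the low temperature avoids γ-deprotonation at C6, and the C9 epimers converge in step 6.

Step 5
Reactants: 9 (3R,6R)-3-hydroxy-9-vinyl-α-ionol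
Product: 10 (3R,6R)-3-palmitoyloxy-9-vinyl-α-ionol (3-O-hexadecanoate of 9, tertiary hydroxyl free)
Conditions: palmitoyl chloride (1.1 equiv), Et3N, DMAP (cat.), CH2Cl2, 0 °C
Reagents that add atoms: palmitoyl chloride, CCCCCCCCCCCCCCCC(Cl)=O
Why: DMAP-catalysed acylation distinguishes the secondary from the tertiary bis-allylic hydroxyl on steric grounds and proceeds at oxygen, so C3' keeps its configuration.

Step 6
Reactants: 10 (3R,6R)-3-palmitoyloxy-9-vinyl-α-ionol
Product: 11 ε-C15 phosphonium bromide {(2E,4E)-5-[(1R,4R)-4-(hexadecanoyloxy)-2,6,6-trimethylcyclohex-2-en-1-yl]-3-methylpenta-2,4-dienyl}triphenylphosphonium bromide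
Conditions: PPh3·HBr (1.05 equiv), CH2Cl2, 0 °C to rt
Reagents that add atoms: triphenylphosphine hydrobromide, Br.c1ccc(cc1)P(c1ccccc1)c1ccccc1
Why: Classical Wittig-salt formation by SN1' reaction: the tertiary bis-allylic carbinol ionizes to a pentadienyl cation that PPh3 captures at the unhindered primary terminus C11', with E geometry at C9'=C10' favored. The secondary allylic ester should ionize far more slowly.

Step 7
Reactants: 3 3,4-didehydro-β-ionone
Product: 12 3,4-didehydro-β-ionone ethylene ketal [2-methyl-2-[(E)-2-(2,6,6-trimethylcyclohexa-1,3-dien-1-yl)ethenyl]-1,3-dioxolane]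
Conditions: 1,2-bis(trimethylsilyloxy)ethane, TMSOTf (cat.), CH2Cl2, −78 to −20 °C; pyridine quench
Reagents that add atoms: 1,2-bis(trimethylsilyloxy)ethane, C[Si](C)(C)OCCO[Si](C)(C)C
Why: Silyl-triflate-catalysed ketalisation with the bis-silyl ether works at low temperature without protic acid, so the triene should not migrate; the ketone must be masked against the borane.

Step 8
Reactants: 12 3,4-didehydro-β-ionone ethylene ketal
Product: 15 (R)-3-hydroxy-β-ionone, via alkyldiisopinocampheylborane 13 (not isolated), via hydroxy ketal 14 (not isolated)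
Conditions: (+)-Ipc2BH (1.3 equiv), THF, −25 °C; 3 M NaOH, 30% H2O2, 0 °C to rt; then 1 M aq. HCl, THF, rt
Reagents that add atoms: hydrogen peroxide, OO; water, O
Why: Asymmetric hydroboration with diisopinocampheylborane, the reagent of choice for cis-disubstituted alkenes; boron goes to C3, away from the methyl-bearing C5, and the face is chosen by the reagent. Oxidation proceeds with retention and the acid then hydrolyses the allylic ketal.

Step 9
Reactants: 15 (R)-3-hydroxy-β-ionone
Product: 16 (3R)-3-hydroxy-9-vinyl-β-ionol [(E)-5-[(4R)-4-hydroxy-2,6,6-trimethylcyclohex-1-en-1-yl]-3-methylpenta-1,4-dien-3-ol, C9 epimers]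
Conditions: CH2=CHMgBr (3 equiv), THF, −20 to 0 °C; then H2O/aq. NH4Cl
Reagents that add atoms: vinylmagnesium bromide, C=C[Mg]Br
Why: 1,2-addition of the vinyl Grignard reagent to the dienone carbonyl, as in step 4.

Step 10
Reactants: 16 (3R)-3-hydroxy-9-vinyl-β-ionol
Product: 17 (3R)-3-myristoyloxy-9-vinyl-β-ionol (3-O-tetradecanoate of 16, tertiary hydroxyl free)
Conditions: myristoyl chloride (1.1 equiv), Et3N, DMAP (cat.), CH2Cl2, 0 °C
Reagents that add atoms: myristoyl chloride, CCCCCCCCCCCCCC(Cl)=O
Why: Selective acylation of the secondary over the tertiary hydroxyl, with retention at C3, as in step 5.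

Step 11
Reactants: 17 (3R)-3-myristoyloxy-9-vinyl-β-ionol
Product: 18 β-C15 phosphonium bromide {(2E,4E)-5-[(4R)-4-(tetradecanoyloxy)-2,6,6-trimethylcyclohex-1-en-1-yl]-3-methylpenta-2,4-dienyl}triphenylphosphonium bromide
Conditions: PPh3·HBr (1.05 equiv), CH2Cl2, 0 °C to rt
Reagents that add atoms: triphenylphosphine hydrobromide, Br.c1ccc(cc1)P(c1ccccc1)c1ccccc1
Why: Same SN1' salt formation as step 6; here the ester is not allylic and is inert.

Step 12
Reactants: 11 ε-C15 phosphonium bromide; 19 (2E,4E,6E)-2,7-dimethylocta-2,4,6-trienedial (3 equiv)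
Product: 21 C25 aldehyde (3R,6R)-3-palmitoyloxy-12'-apo-ε-caroten-12'-al, via ε-C15 ylide 20 (not isolated)
Conditions: 1,2-epoxybutane, 63 °C, dark, Ar; then n-heptane, 90 °C (Z to E); chromatography
Reagents that add atoms: none
Why: Wittig olefination in which bromide opens the epoxide and the resulting alkoxide generates the ylide at low concentration, so no free base meets the ester or H6'. The excess of the symmetrical dialdehyde should favor mono-olefination, and Z isomers at the new C11'=C12' bond equilibrate thermally to E.

Step 13
Reactants: 21 C25 aldehyde; 18 β-C15 phosphonium bromide (1.2 equiv)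
Product: 23 (3R,3'R,6'R)-lutein 3-O-myristate 3'-O-palmitate (CNP0230054.1), via β-C15 ylide 22 (not isolated)
Conditions: 1,2-epoxybutane, 63 °C, dark, Ar; then n-heptane, 90 °C (Z to E); crystallization
Reagents that add atoms: none
Why: Second Wittig olefination under the same base-free conditions forms C11=C12; no stereocenter is touched, and thermal equilibration followed by crystallization should give the all-E diester.

## Compound list

1 | β-ionone | CC(=O)/C=C/C1=C(C)CCCC1(C)C | starting material
2 | 4-bromo-β-ionone (racemic) | CC(=O)/C=C/C1=C(C)C(Br)CCC1(C)C | intermediate (not isolated)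
3 | 3,4-didehydro-β-ionone | CC(=O)/C=C/C1=C(C)C=CCC1(C)C | intermediate
4 | (3R,4S)-3,4-epoxy-β-ionone | CC(=O)/C=C/C1=C(C)[C@@H]2O[C@@H]2CC1(C)C | intermediate
5 | (3R,4S)-3-hydroxy-4-[N-(2-nitrophenylsulfonyl)-N'-(propan-2-ylidene)hydrazinyl]-β-ionone (3,4-cis) | CC(=O)/C=C/C1=C(C)[C@H](N(N=C(C)C)S(=O)(=O)c2ccccc2[N+](=O)[O-])[C@H](O)CC1(C)C | intermediate (not isolated)
6 | (3R,4S)-3-hydroxy-4-[1-(2-nitrophenylsulfonyl)hydrazinyl]-β-ionone | CC(=O)/C=C/C1=C(C)[C@H](N(N)S(=O)(=O)c2ccccc2[N+](=O)[O-])[C@H](O)CC1(C)C | intermediate (not isolated)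
7 | (3R,4S)-4-diazenyl-3-hydroxy-β-ionone | CC(=O)/C=C/C1=C(C)[C@H](N=N)[C@H](O)CC1(C)C | intermediate (not isolated)
8 | (3R,6R)-3-hydroxy-α-ionone | O[C@H]1C=C(C)[C@H](/C=C/C(C)=O)C(C)(C)C1 | intermediate
9 | (3R,6R)-3-hydroxy-9-vinyl-α-ionol (C9 epimers) | O[C@H]1C=C(C)[C@H](/C=C/C(C)(O)C=C)C(C)(C)C1 | intermediate
10 | (3R,6R)-3-palmitoyloxy-9-vinyl-α-ionol (C9 epimers) | CCCCCCCCCCCCCCCC(=O)O[C@H]1C=C(C)[C@H](/C=C/C(C)(O)C=C)C(C)(C)C1 | intermediate
11 | ε-C15 phosphonium bromide | CCCCCCCCCCCCCCCC(=O)O[C@H]1C=C(C)[C@H](/C=C/C(C)=C/C[P+](c2ccccc2)(c2ccccc2)c2ccccc2)C(C)(C)C1.[Br-] | intermediate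
12 | 3,4-didehydro-β-ionone ethylene ketal | CC1(/C=C/C2=C(C)C=CCC2(C)C)OCCO1 | intermediate
13 | (3R)-3-(diisopinocampheylboryl)-β-ionone ethylene ketal | CC1(/C=C/C2=C(C)C[C@@H](B([C@H]3C[C@H]4C[C@H](C4(C)C)[C@@H]3C)[C@H]3C[C@H]4C[C@H](C4(C)C)[C@@H]3C)CC2(C)C)OCCO1 | intermediate (not isolated)
14 | (3R)-3-hydroxy-β-ionone ethylene ketal | CC1(/C=C/C2=C(C)C[C@@H](O)CC2(C)C)OCCO1 | intermediate (not isolated)
15 | (R)-3-hydroxy-β-ionone | CC(=O)/C=C/C1=C(C)C[C@@H](O)CC1(C)C | intermediate
16 | (3R)-3-hydroxy-9-vinyl-β-ionol (C9 epimers) | CC(O)(C=C)/C=C/C1=C(C)C[C@@H](O)CC1(C)C | intermediate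
17 | (3R)-3-myristoyloxy-9-vinyl-β-ionol (C9 epimers) | CCCCCCCCCCCCCC(=O)O[C@@H]1CC(C)=C(/C=C/C(C)(O)C=C)C(C)(C)C1 | intermediate
18 | β-C15 phosphonium bromide | CCCCCCCCCCCCCC(=O)O[C@@H]1CC(C)=C(/C=C/C(C)=C/C[P+](c2ccccc2)(c2ccccc2)c2ccccc2)C(C)(C)C1.[Br-] | intermediate
19 | (2E,4E,6E)-2,7-dimethylocta-2,4,6-trienedial | O=C/C(C)=C/C=C/C=C(C)/C=O | starting material
20 | ε-C15 ylide | CCCCCCCCCCCCCCCC(=O)O[C@H]1C=C(C)[C@H](/C=C/C(C)=C/C=P(c2ccccc2)(c2ccccc2)c2ccccc2)C(C)(C)C1 | intermediate (not isolated)
21 | (3R,6R)-3-palmitoyloxy-12'-apo-ε-caroten-12'-al (C25 aldehyde) | CCCCCCCCCCCCCCCC(=O)O[C@H]1C=C(C)[C@H](/C=C/C(C)=C/C=C/C(C)=C/C=C/C=C(C)/C=O)C(C)(C)C1 | intermediate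
22 | β-C15 ylide | CCCCCCCCCCCCCC(=O)O[C@@H]1CC(C)=C(/C=C/C(C)=C/C=P(c2ccccc2)(c2ccccc2)c2ccccc2)C(C)(C)C1 | intermediate (not isolated)
23 | (3R,3'R,6'R)-lutein 3-O-myristate 3'-O-palmitate | CCCCCCCCCCCCCCCC(=O)O[C@H]1C=C(C)[C@H](/C=C/C(C)=C/C=C/C(C)=C/C=C/C=C(C)/C=C/C=C(C)/C=C/C2=C(C)C[C@@H](OC(=O)CCCCCCCCCCCCC)CC2(C)C)C(C)(C)C1 | target

## Step count and risk

Total steps: 13. Longest linear sequence: 8 steps (1, 2, 3, 4, 5, 6, 12, 13).

**Step 3 (key step, proposed new method).** Most likely to go wrong:
- the palladium allyl intermediate may undergo β-hydride elimination or isomerize the vinyl epoxide to a ketone before the bulky nitrogen nucleophile reaches the hindered C4;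
- the diazene may lose N2 by a stepwise path, placing hydrogen at C4 or C8 and giving conjugated or retro isomers;
- the sulfinic acid set free may ionize the new allylic alcohol.

Fallback with known reaction types, from 4 back to 8. Formic acid (buffered with sodium formate, 0 °C) opens the epoxide at the allylic carbon C4 with inversion; the enone makes the epoxide electron-poor and should hold the opening to the SN2 side. This gives (3R,4R)-4-formyloxy-3-hydroxy-β-ionone F1. Pd(OAc)2/n-Bu3P in THF then effects decarboxylative hydrogenolysis of the allylic formate. Palladium ionizes anti to the formate, which puts it on the face of O3, and the hydride is passed from palladium to the more substituted terminus C6 on that face, giving 8.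

**Step 2.** Most likely to go wrong: poor facial selectivity of the oxo-manganese catalyst on a cyclic diene with a methyl group on the neighbouring sp2 carbon, and partial epoxidation of C5=C6. Fallback by resolution instead of asymmetric catalysis, from 3 back to 8:
- Uncatalysed m-CPBA epoxidation of 3 gives 4 together with its enantiomer (3S,4R)-3,4-epoxy-β-ionone F2.
- Step 3 on the racemate gives 8 together with (3S,6S)-3-hydroxy-α-ionone F6, the latter through the enantiomeric hydrazone adduct F3, the enantiomeric N-sulfonylhydrazine F4 and the enantiomeric diazene F5. The trans relationship is still fixed by the mechanism.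
- A lipase (Burkholderia cepacia) with vinyl acetate should, by the size rule for secondary alcohols with the C1Me2 side as the large group, acetylate the (3S,6S)-alcohol to (3S,6S)-3-acetoxy-α-ionone F7 and leave 8 as the free alcohol, separable by chromatography.

**Step 8.** Most likely to go wrong: boron addition at C4 instead of C3 (the allylic position of a conjugated diene), or a face choice opposite to the model. Fallback that draws the β-ring from the epoxide already made for the ε-ring and corrects the configuration by inversion, from 4 back to 17: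
- LiAlH4 in Et2O at −20 °C opens the allylic C4–O bond by hydride and reduces the ketone, giving (3S)-3-hydroxy-β-ionol F8.
- MnO2 reoxidizes only the allylic C9 carbinol, giving (S)-3-hydroxy-β-ionone F9.
- Vinylmagnesium bromide gives (3S)-3-hydroxy-9-vinyl-β-ionol F10.
- A Mitsunobu reaction with myristic acid, PPh3 and DIAD esterifies the secondary hydroxyl with inversion and gives 17.

**Step 6.** Most likely to go wrong: ionization of the allylic C3'–O ester by HBr alongside the tertiary carbinol, leading to allylic substitution, epimerization at C3' or elimination, and loss of H6' from the pentadienyl cation toward a retro triene. Fallback without any carbocation, from 8 back to 11: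
- A Horner–Wadsworth–Emmons reaction of 8 with triethyl phosphonoacetate (NaH, THF) gives ethyl (2E,4E)-5-[(1R,4R)-4-hydroxy-2,6,6-trimethylcyclohex-2-en-1-yl]-3-methylpenta-2,4-dienoate F11.
- DIBAL-H at −78 °C gives the corresponding dienol, (2E,4E)-5-[(1R,4R)-4-hydroxy-2,6,6-trimethylcyclohex-2-en-1-yl]-3-methylpenta-2,4-dien-1-ol F12.
- Corey–Kim bromination (NBS, Me2S, −20 °C) converts only the primary allylic hydroxyl into the bromide, (1R,4R)-4-[(1E,3E)-5-bromo-3-methylpenta-1,3-dienyl]-3,5,5-trimethylcyclohex-2-en-1-ol F13.
- PPh3 displaces the bromide to give the hydroxy phosphonium bromide F14.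
- Palmitoyl chloride/pyridine acylates the salt to 11.

**Step 12.** Most likely to go wrong: double olefination of the symmetrical dialdehyde and incomplete Z-to-E equilibration at the new double bond, with thermal stress on the allylic ester. Fallback with a desymmetrized C10 unit, from 19 back to 21:
- Mono-acetalization of 19 with 2,2-dimethylpropane-1,3-diol (cat. acid) gives (2E,4E,6E)-7-(5,5-dimethyl-1,3-dioxan-2-yl)-2-methylocta-2,4,6-trienal F15.
- Wittig reaction of F15 with 11 under the conditions of step 12 gives the C25 acetal F16.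
- Aqueous oxalic acid in THF releases the aldehyde 21.

## Further compounds

F1 | step 3 | (3R,4R)-4-formyloxy-3-hydroxy-β-ionone | CC(=O)/C=C/C1=C(C)[C@@H](OC=O)[C@H](O)CC1(C)C
F2 | step 2 | (3S,4R)-3,4-epoxy-β-ionone (enantiomer of 4) | CC(=O)/C=C/C1=C(C)[C@H]2O[C@H]2CC1(C)C
F3 | step 2 | (3S,4R)-3-hydroxy-4-[N-(2-nitrophenylsulfonyl)-N'-(propan-2-ylidene)hydrazinyl]-β-ionone (enantiomer of 5) | CC(=O)/C=C/C1=C(C)[C@@H](N(N=C(C)C)S(=O)(=O)c2ccccc2[N+](=O)[O-])[C@@H](O)CC1(C)C
F4 | step 2 | (3S,4R)-3-hydroxy-4-[1-(2-nitrophenylsulfonyl)hydrazinyl]-β-ionone (enantiomer of 6) | CC(=O)/C=C/C1=C(C)[C@@H](N(N)S(=O)(=O)c2ccccc2[N+](=O)[O-])[C@@H](O)CC1(C)C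
F5 | step 2 | (3S,4R)-4-diazenyl-3-hydroxy-β-ionone (enantiomer of 7) | CC(=O)/C=C/C1=C(C)[C@@H](N=N)[C@@H](O)CC1(C)C
F6 | step 2 | (3S,6S)-3-hydroxy-α-ionone | O[C@@H]1C=C(C)[C@@H](/C=C/C(C)=O)C(C)(C)C1
F7 | step 2 | (3S,6S)-3-acetoxy-α-ionone | CC(=O)O[C@@H]1C=C(C)[C@@H](/C=C/C(C)=O)C(C)(C)C1
F8 | step 8 | (3S)-3-hydroxy-β-ionol (C9 epimers) | CC(O)/C=C/C1=C(C)C[C@H](O)CC1(C)C
F9 | step 8 | (S)-3-hydroxy-β-ionone | CC(=O)/C=C/C1=C(C)C[C@H](O)CC1(C)C
F10 | step 8 | (3S)-3-hydroxy-9-vinyl-β-ionol (C9 epimers) | CC(O)(C=C)/C=C/C1=C(C)C[C@H](O)CC1(C)C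
F11 | step 6 | ethyl (2E,4E)-5-[(1R,4R)-4-hydroxy-2,6,6-trimethylcyclohex-2-en-1-yl]-3-methylpenta-2,4-dienoate | O[C@H]1C=C(C)[C@H](/C=C/C(C)=C/C(=O)OCC)C(C)(C)C1
F12 | step 6 | (2E,4E)-5-[(1R,4R)-4-hydroxy-2,6,6-trimethylcyclohex-2-en-1-yl]-3-methylpenta-2,4-dien-1-ol | O[C@H]1C=C(C)[C@H](/C=C/C(C)=C/CO)C(C)(C)C1
F13 | step 6 | (1R,4R)-4-[(1E,3E)-5-bromo-3-methylpenta-1,3-dienyl]-3,5,5-trimethylcyclohex-2-en-1-ol | O[C@H]1C=C(C)[C@H](/C=C/C(C)=C/CBr)C(C)(C)C1
F14 | step 6 | {(2E,4E)-5-[(1R,4R)-4-hydroxy-2,6,6-trimethylcyclohex-2-en-1-yl]-3-methylpenta-2,4-dienyl}triphenylphosphonium bromide | O[C@H]1C=C(C)[C@H](/C=C/C(C)=C/C[P+](c2ccccc2)(c2ccccc2)c2ccccc2)C(C)(C)C1.[Br-]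
F15 | step 12 | (2E,4E,6E)-7-(5,5-dimethyl-1,3-dioxan-2-yl)-2-methylocta-2,4,6-trienal | O=C/C(C)=C/C=C/C=C(C)/C1OCC(C)(C)CO1
F16 | step 12 | (3R,6R)-3-palmitoyloxy-12'-apo-ε-caroten-12'-al 2,2-dimethylpropane-1,3-diyl acetal | CCCCCCCCCCCCCCCC(=O)O[C@H]1C=C(C)[C@H](/C=C/C(C)=C/C=C/C(C)=C/C=C/C=C(C)/C2OCC(C)(C)CO2)C(C)(C)C1
A1 | alternative 1 | (R)-α-ionone | C1C=C(C)[C@H](/C=C/C(C)=O)C(C)(C)C1
A2 | alternative 1 | (6R)-3-oxo-α-ionone | O=C1C=C(C)[C@H](/C=C/C(C)=O)C(C)(C)C1
A3 | alternative 1 | (3R,3'R,6'R)-lutein | O[C@H]1C=C(C)[C@H](/C=C/C(C)=C/C=C/C(C)=C/C=C/C=C(C)/C=C/C=C(C)/C=C/C2=C(C)C[C@@H](O)CC2(C)C)C(C)(C)C1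
A4 | alternative 2 | cis-3,4-epoxide of 2,6,6-trimethylcyclohexa-1,3-diene (oxygen on the face of the future O3') | CC1=CC(C)(C)C[C@H]2O[C@@H]12
A5 | alternative 3 | (3R)-3-myristoyloxyretinal | CCCCCCCCCCCCCC(=O)O[C@@H]1CC(C)=C(/C=C/C(C)=C/C=C/C(C)=C/C=O)C(C)(C)C1
A6 | alternative 3 | (3R,6R)-3-palmitoyloxy-α-retinal | CCCCCCCCCCCCCCCC(=O)O[C@H]1C=C(C)[C@H](/C=C/C(C)=C/C=C/C(C)=C/C=O)C(C)(C)C1
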